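The dihydropyridine ring is closed late, on a finished biaryl. On the isoquinoline benzo ring (C4a to C8a) exactly one C–H bond lies ortho to the ketoxime carbon: the future C4a, beside C5–H. The other ortho carbon carries the C8 methoxy group. A chiral cyclopentadienyl rhodium catalyst cleaves this bond, inserts propene and closes the N–C3 bond with the oxime N–O bond as internal oxidant. One operation thus forms C4–C4a and N–C3, sets the C3 stereocentre and delivers the C1=N imine at the oxidation level of the target. The precursor is the O-pivaloyl oxime of a MOM-protected biaryl methyl ketone, made by Negishi coupling of a Stobbe-derived bromonaphthalene with an iodoacetophenone.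

Key step: step 13

Assumption: the structure defines only the stereocentre C3 (S) and leaves the biaryl axis open, so the route controls C3 alone and the 3S product is taken as the target whatever the sense of the axis (the two rotamers may be separable atropisomers).

Step 1
Reactants: 1 2-bromo-5-methoxybenzaldehyde; 2 diethyl succinate
Product: 3 (E)-4-(2-bromo-5-methoxyphenyl)-3-(ethoxycarbonyl)but-3-enoic acid
Conditions: KOtBu, tBuOH, reflux; then aq HCl
Reagents that add atoms: none
Why: Stobbe condensation, in which the succinate enolate adds to the non-enolisable aldehyde, the alkoxide lactonises onto the distal ester and base opens the lactone by elimination, so that the half-ester forms with the aryl group trans to the retained ester (E), the geometry needed for the ring closure that follows.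

Step 2
Reactants: 3 (E)-4-(2-bromo-5-methoxyphenyl)-3-(ethoxycarbonyl)but-3-enoic acid
Product: 4 ethyl 4-acetoxy-8-bromo-5-methoxynaphthalene-2-carboxylate
Conditions: Ac2O, NaOAc (cat), reflux
Reagents that add atoms: acetic anhydride, CC(=O)OC(C)=O
Why: Intramolecular Friedel–Crafts acylation of the mixed anhydride can only go to the one free position ortho to the side chain (the other carries bromine), a position activated by the ortho methoxy group, and the naphthol formed by enolisation is acetylated in the same flask.

Step 3
Reactants: 4 ethyl 4-acetoxy-8-bromo-5-methoxynaphthalene-2-carboxylate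
Product: 5 ethyl 8-bromo-4-hydroxy-5-methoxynaphthalene-2-carboxylate
Conditions: K2CO3 (0.2 equiv), EtOH, rt
Reagents that add atoms: none
Why: Base-catalysed transesterification removes the phenolic acetate, a far better acyl donor than the aryl carboxylic ester, and ethanol as the alcohol leaves the ethyl ester as it is.

Step 4
Reactants: 5 ethyl 8-bromo-4-hydroxy-5-methoxynaphthalene-2-carboxylate
Product: 6 ethyl 8-bromo-5-methoxy-4-(methoxymethoxy)naphthalene-2-carboxylate
Conditions: MOMCl, iPr2NEt, CH2Cl2, 0 °C to 40 °C
Reagents that add atoms: chloromethyl methyl ether (MOMCl), COCCl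
Why: Williamson-type O-alkylation of the naphthoxide with the reactive chloromethyl ether gives the MOM acetal, which should withstand the hydride, organometallic, palladium and rhodium steps and is removed by acid in the last step.

Step 5
Reactants: 6 ethyl 8-bromo-5-methoxy-4-(methoxymethoxy)naphthalene-2-carboxylate
Product: 7 [8-bromo-5-methoxy-4-(methoxymethoxy)naphthalen-2-yl]methanol
Conditions: LiAlH4, THF, 0 °C; aq work-up
Reagents that add atoms: none
Why: Hydride reduction of the ester to the primary benzylic alcohol, under conditions (0 °C) that leave the aryl bromide and the acetal alone.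

Step 6
Reactants: 7 [8-bromo-5-methoxy-4-(methoxymethoxy)naphthalen-2-yl]methanol
Product: 9 5-bromo-8-methoxy-1-(methoxymethoxy)-3-methylnaphthalene, via benzylic mesylate 8 (not isolated)
Conditions: MsCl, Et3N, THF, 0 °C; then LiEt3BH, 0 °C to rt
Reagents that add atoms: none
Why: Mesylation of the primary benzylic alcohol and SN2 displacement of the sulfonate by the strong hydride donor LiEt3BH in the same flask turn CH2OH into CH3 (deoxygenation by hydride substitution), the aryl bromide being slow to react with this reagent at or below room temperature.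

Step 7
Reactants: 10 1-(2,4-dihydroxyphenyl)ethanone
Product: 11 1-(2,4-dihydroxy-3-iodophenyl)ethanone
Conditions: I2 (0.4 equiv), HIO3 (0.2 equiv), EtOH/H2O, 35 °C
Reagents that add atoms: iodine, II; iodic acid, OI(=O)=O
Why: Electrophilic aromatic iodination, steered to C3 between the two hydroxyl groups by the bond fixation that the chelated ortho-hydroxy ketone imposes, with iodic acid re-oxidising the iodide so that both iodine atoms of I2 are used.

Step 8
Reactants: 11 1-(2,4-dihydroxy-3-iodophenyl)ethanone
Product: 12 1-[2-hydroxy-3-iodo-4-(methoxymethoxy)phenyl]ethanone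
Conditions: MOMCl (1.05 equiv), K2CO3, acetone, 0 °C to rt
Reagents that add atoms: chloromethyl methyl ether (MOMCl), COCCl
Why: The 2-hydroxyl group is locked in a hydrogen bond to the acetyl oxygen, so Williamson alkylation with one equivalent of the chloromethyl ether and a weak base should take the free and more acidic 4-hydroxyl group only.

Step 9
Reactants: 12 1-[2-hydroxy-3-iodo-4-(methoxymethoxy)phenyl]ethanone
Product: 13 1-[3-iodo-2-methoxy-4-(methoxymethoxy)phenyl]ethanone
Conditions: MeI (excess), K2CO3, DMF, 40 °C
Reagents that add atoms: iodomethane, CI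
Why: Williamson methylation of the remaining chelated and flanked phenol with excess iodomethane in a dipolar solvent, conditions that the acetal, the aryl iodide and the ketone tolerate.

Step 10
Reactants: 9 5-bromo-8-methoxy-1-(methoxymethoxy)-3-methylnaphthalene; 13 1-[3-iodo-2-methoxy-4-(methoxymethoxy)phenyl]ethanone
Product: 16 1-[2-methoxy-4-(methoxymethoxy)-3-[4-methoxy-5-(methoxymethoxy)-7-methylnaphthalen-1-yl]phenyl]ethanone, via naphthyllithium 14 (not isolated), via naphthylzinc chloride 15 (not isolated)
Conditions: 9, n-butyllithium (1.0 equiv), THF, −78 °C; ZnCl2, −78 °C to rt; then 13, Pd2(dba)3 (2 mol %), SPhos (8 mol %), THF, 60 °C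
Reagents that add atoms: none
Why: Negishi cross-coupling, in which bromine–lithium exchange at −78 °C outruns ortho-lithiation, the arylzinc chloride leaves the ketone alone, and SPhos-ligated zerovalent palladium is suited to joining a doubly ortho-substituted aryl iodide to a 1-naphthyl metal; the new biaryl axis forms without stereocontrol.

Step 11
Reactants: 16 1-[2-methoxy-4-(methoxymethoxy)-3-[4-methoxy-5-(methoxymethoxy)-7-methylnaphthalen-1-yl]phenyl]ethanone
Product: 17 (E)-1-[2-methoxy-4-(methoxymethoxy)-3-[4-methoxy-5-(methoxymethoxy)-7-methylnaphthalen-1-yl]phenyl]ethanone oxime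
Conditions: NH2OH·HCl, NaOAc, EtOH/H2O, 70 °C
Reagents that add atoms: hydroxylamine hydrochloride, NO.Cl
Why: Condensation of the ketone with hydroxylamine (oxime formation) should give mainly the E oxime, in which the oxygen points away from the ortho-substituted aryl ring and the nitrogen lone pair towards the free ortho C–H bond.

Step 12
Reactants: 17 (E)-1-[2-methoxy-4-(methoxymethoxy)-3-[4-methoxy-5-(methoxymethoxy)-7-methylnaphthalen-1-yl]phenyl]ethanone oxime
Product: 18 (E)-1-[2-methoxy-4-(methoxymethoxy)-3-[4-methoxy-5-(methoxymethoxy)-7-methylnaphthalen-1-yl]phenyl]ethanone O-pivaloyl oxime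
Conditions: PivCl, Et3N, DMAP (5 mol %), CH2Cl2, 0 °C
Reagents that add atoms: pivaloyl chloride, CC(C)(C)C(=O)Cl
Why: O-Acylation of the oxime installs the N–O ester that serves as internal oxidant in the next step and keeps the oxime geometry.

Step 13
Reactants: 18 (E)-1-[2-methoxy-4-(methoxymethoxy)-3-[4-methoxy-5-(methoxymethoxy)-7-methylnaphthalen-1-yl]phenyl]ethanone O-pivaloyl oxime; 19 propene
Product: 20 (3S)-8-methoxy-6-(methoxymethoxy)-7-[4-methoxy-5-(methoxymethoxy)-7-methylnaphthalen-1-yl]-1,3-dimethyl-3,4-dihydroisoquinoline
Conditions: (R)-(Cpx)Rh(C2H4)2 (5 mol %; Cpx = cyclopentadienyl ring joined through two CH2 groups to C2 and C2' of 3,3'-dimethoxy-1,1'-binaphthyl), (BzO)2 (5 mol %), CsOPiv (30 mol %), propene (3 bar), CF3CH2OH, 40 °C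
Reagents that add atoms: none
Why: Proposed new method: the monovalent rhodium precatalyst is oxidised by the peroxide to a trivalent rhodium carboxylate, which binds the oxime nitrogen, cleaves the only ortho C–H bond by concerted metalation–deprotonation to a five-membered rhodacycle, inserts propene into the Rh–aryl bond with the aryl group going to the CH2 terminus, and then forms the N–C3 bond from the seven-membered rhodacycle while the N–O bond breaks and pivalic acid leaves, which returns trivalent rhodium without an external oxidant. The closest known reaction types are the cyclopentadienyl-rhodium-catalysed C–H activation and annulation of N-acyloxybenzamides with alkenes to 3,4-dihydroisoquinolones, which chiral cyclopentadienyl ligands make enantioselective, and the annulation of unsaturated oxime pivalates with alkenes to 2,3-dihydropyridines; the combination of an aryl ketoxime ester, a simple 1-alkene and enantiocontrol is the new element. The six-membered nitrogen ring is closed as a formal [4+2] annulation of the C=C–C=N unit of the aryl ketoxime with the alkene, the ring-closing event being C–N bond formation at rhodium. C3 is set in the migratory insertion, where the binaphthyl wall of the ligand decides which face of propene meets the Rh–aryl bond, and it is carried through the C–N bond formation with retention; the (R) ligand is proposed for the 3S product, and its antipode is the remedy should the sense of induction prove opposite. The step needs site selectivity, which the substitution pattern secures because the second ortho position carries the methoxy group and the naphthalene C–H bonds have no directing group, regioselectivity of insertion, which bulky cyclopentadienyl ligands are known to steer towards the 3-alkyl isomer, and C–N bond formation faster than beta-hydride elimination, which the chelating O-acyl group of the oxime is expected to favour. The remote biaryl axis is not influenced, and both atropisomers carry 3S.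

Step 14
Reactants: 20 (3S)-8-methoxy-6-(methoxymethoxy)-7-[4-methoxy-5-(methoxymethoxy)-7-methylnaphthalen-1-yl]-1,3-dimethyl-3,4-dihydroisoquinoline
Product: 21 (3S)-7-(5-hydroxy-4-methoxy-7-methylnaphthalen-1-yl)-8-methoxy-1,3-dimethyl-3,4-dihydroisoquinolin-6-ol
Conditions: HCl (3 M in MeOH), 40 °C; then aq NaHCO3
Reagents that add atoms: none
Why: Acid-catalysed acetal exchange with methanol (MOM cleavage) frees both phenols while the cyclic imine is held as its iminium salt, which offers no path to epimerisation at C3, and mild base returns the free base.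

Compound list
1 | 2-bromo-5-methoxybenzaldehyde | O=Cc1cc(OC)ccc1Br | starting material
2 | diethyl succinate | CCOC(=O)CCC(=O)OCC | starting material
3 | (E)-4-(2-bromo-5-methoxyphenyl)-3-(ethoxycarbonyl)but-3-enoic acid | CCOC(=O)/C(CC(=O)O)=C/c1cc(OC)ccc1Br | intermediate
4 | ethyl 4-acetoxy-8-bromo-5-methoxynaphthalene-2-carboxylate | CCOC(=O)c1cc(OC(C)=O)c2c(OC)ccc(Br)c2c1 | intermediate
5 | ethyl 8-bromo-4-hydroxy-5-methoxynaphthalene-2-carboxylate | CCOC(=O)c1cc(O)c2c(OC)ccc(Br)c2c1 | intermediate
6 | ethyl 8-bromo-5-methoxy-4-(methoxymethoxy)naphthalene-2-carboxylate | CCOC(=O)c1cc(OCOC)c2c(OC)ccc(Br)c2c1 | intermediate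
7 | [8-bromo-5-methoxy-4-(methoxymethoxy)naphthalen-2-yl]methanol | OCc1cc(OCOC)c2c(OC)ccc(Br)c2c1 | intermediate
8 | [8-bromo-5-methoxy-4-(methoxymethoxy)naphthalen-2-yl]methyl methanesulfonate | CS(=O)(=O)OCc1cc(OCOC)c2c(OC)ccc(Br)c2c1 | intermediate
9 | 5-bromo-8-methoxy-1-(methoxymethoxy)-3-methylnaphthalene | Cc1cc(OCOC)c2c(OC)ccc(Br)c2c1 | intermediate
10 | 1-(2,4-dihydroxyphenyl)ethanone (2,4-dihydroxyacetophenone) | CC(=O)c1ccc(O)cc1O | starting material
11 | 1-(2,4-dihydroxy-3-iodophenyl)ethanone | CC(=O)c1ccc(O)c(I)c1O | intermediate
12 | 1-[2-hydroxy-3-iodo-4-(methoxymethoxy)phenyl]ethanone | CC(=O)c1ccc(OCOC)c(I)c1O | intermediate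
13 | 1-[3-iodo-2-methoxy-4-(methoxymethoxy)phenyl]ethanone | CC(=O)c1ccc(OCOC)c(I)c1OC | intermediate
14 | [4-methoxy-5-(methoxymethoxy)-7-methylnaphthalen-1-yl]lithium | [Li]c1ccc(OC)c2c(OCOC)cc(C)cc12 | intermediate
15 | chloro[4-methoxy-5-(methoxymethoxy)-7-methylnaphthalen-1-yl]zinc | Cl[Zn]c1ccc(OC)c2c(OCOC)cc(C)cc12 | intermediate
16 | 1-[2-methoxy-4-(methoxymethoxy)-3-[4-methoxy-5-(methoxymethoxy)-7-methylnaphthalen-1-yl]phenyl]ethanone | CC(=O)c1ccc(OCOC)c(-c2ccc(OC)c3c(OCOC)cc(C)cc23)c1OC | intermediate
17 | (E)-1-[2-methoxy-4-(methoxymethoxy)-3-[4-methoxy-5-(methoxymethoxy)-7-methylnaphthalen-1-yl]phenyl]ethanone oxime | C/C(=N\O)c1ccc(OCOC)c(-c2ccc(OC)c3c(OCOC)cc(C)cc23)c1OC | intermediate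
18 | (E)-1-[2-methoxy-4-(methoxymethoxy)-3-[4-methoxy-5-(methoxymethoxy)-7-methylnaphthalen-1-yl]phenyl]ethanone O-pivaloyl oxime | C/C(=N\OC(=O)C(C)(C)C)c1ccc(OCOC)c(-c2ccc(OC)c3c(OCOC)cc(C)cc23)c1OC | intermediate
19 | propene | C=CC | starting material
20 | (3S)-8-methoxy-6-(methoxymethoxy)-7-[4-methoxy-5-(methoxymethoxy)-7-methylnaphthalen-1-yl]-1,3-dimethyl-3,4-dihydroisoquinoline | COc1c2c(cc(OCOC)c1-c1ccc(OC)c3c(OCOC)cc(C)cc13)C[C@H](C)N=C2C | intermediate
21 | (3S)-7-(5-hydroxy-4-methoxy-7-methylnaphthalen-1-yl)-8-methoxy-1,3-dimethyl-3,4-dihydroisoquinolin-6-ol | COc1c2c(cc(O)c1-c1ccc(OC)c3c(O)cc(C)cc13)C[C@H](C)N=C2C | target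

Total step count: 14. Longest linear sequence: 11 steps (steps 1 to 6, then 10 to 14); steps 7 to 9 form the second branch.

Steps most likely to fail

Step 13. The alkylrhodium intermediate may undergo beta-hydride elimination before the C–N bond forms, which would lead on to the achiral, aromatised isoquinoline. Propene may also insert with the opposite orientation, or its two faces may be poorly distinguished. The fallback uses known chemistry, keeps the same two bonds in one operation and sets out from ketone 16. A King reaction (I2, pyridine, 100 °C; then aq NaOH) degrades the acetyl group to 2-methoxy-4-(methoxymethoxy)-3-[4-methoxy-5-(methoxymethoxy)-7-methylnaphthalen-1-yl]benzoic acid F1. Coupling with O-pivaloylhydroxylamine triflate (EDC, iPr2NEt, CH2Cl2) gives the N-(pivaloyloxy)benzamide F2. The annulation of N-acyloxybenzamides with alkenes under cyclopentadienyl rhodium catalysis is established, including enantioselective variants with chiral cyclopentadienyl ligands and variants with alkyl-substituted alkenes. Applied here with (Cpx)Rh(C2H4)2, (BzO)2 and propene in EtOH at rt, it should give the (3S)-3-methyl-3,4-dihydroisoquinolin-1(2H)-one F3. Boc2O and DMAP give the N-Boc lactam F4, and MeLi in THF at −78 °C opens the activated lactam to the Boc-amino methyl ketone F5. HCl in MeOH then removes the Boc and both MOM groups, and the freed amine condenses with the aryl ketone, so the sequence rejoins the route at target 21.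

Step 10. The halogen–metal exchange may be incomplete or unselective (lithiation next to the MOM group, alkylation of the aryllithium by the butyl bromide formed). Transmetalation and reductive elimination at the doubly ortho-substituted palladium centre may also be slow, which would end in protodemetalation. The fallback avoids the aryllithium and sets out from bromide 9. Miyaura borylation (B2pin2, Pd(dppf)Cl2, KOAc, dioxane, 90 °C) gives the naphthyl pinacol boronate F6. Suzuki–Miyaura coupling of F6 with iodide 13 (Pd(OAc)2, SPhos, K3PO4, toluene/H2O, 90 °C) comes back to the route at ketone 16.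

Step 6. Chloride may displace the mesylate to give a less reactive benzylic chloride, and the hydride may begin to reduce the C–Br bond before the substitution is complete. The fallback replaces hydride substitution by a carbonyl deoxygenation and sets out from alcohol 7. MnO2 in CH2Cl2 gives 8-bromo-5-methoxy-4-(methoxymethoxy)naphthalene-2-carbaldehyde F7, and TsNHNH2 in MeOH gives its tosylhydrazone F8. Reduction of F8 (catecholborane, CHCl3, 0 °C; then NaOAc·3H2O, reflux) with loss of nitrogen returns to the route at bromide 9.

Further compounds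
F1 | step 13 | 2-methoxy-4-(methoxymethoxy)-3-[4-methoxy-5-(methoxymethoxy)-7-methylnaphthalen-1-yl]benzoic acid | OC(=O)c1ccc(OCOC)c(-c2ccc(OC)c3c(OCOC)cc(C)cc23)c1OC
F2 | step 13 | 2-methoxy-4-(methoxymethoxy)-3-[4-methoxy-5-(methoxymethoxy)-7-methylnaphthalen-1-yl]-N-(pivaloyloxy)benzamide | CC(C)(C)C(=O)ONC(=O)c1ccc(OCOC)c(-c2ccc(OC)c3c(OCOC)cc(C)cc23)c1OC
F3 | step 13 | (3S)-8-methoxy-6-(methoxymethoxy)-7-[4-methoxy-5-(methoxymethoxy)-7-methylnaphthalen-1-yl]-3-methyl-3,4-dihydroisoquinolin-1(2H)-one | COc1c2c(cc(OCOC)c1-c1ccc(OC)c3c(OCOC)cc(C)cc13)C[C@H](C)NC2=O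
F4 | step 13 | tert-butyl (3S)-8-methoxy-6-(methoxymethoxy)-7-[4-methoxy-5-(methoxymethoxy)-7-methylnaphthalen-1-yl]-3-methyl-1-oxo-3,4-dihydroisoquinoline-2(1H)-carboxylate | COc1c2c(cc(OCOC)c1-c1ccc(OC)c3c(OCOC)cc(C)cc13)C[C@H](C)N(C(=O)OC(C)(C)C)C2=O
F5 | step 13 | tert-butyl N-[(2S)-1-[2-acetyl-3-methoxy-5-(methoxymethoxy)-4-[4-methoxy-5-(methoxymethoxy)-7-methylnaphthalen-1-yl]phenyl]propan-2-yl]carbamate | COc1c(C(C)=O)c(C[C@H](C)NC(=O)OC(C)(C)C)cc(OCOC)c1-c1ccc(OC)c2c(OCOC)cc(C)cc12
F6 | step 10 | 2-[4-methoxy-5-(methoxymethoxy)-7-methylnaphthalen-1-yl]-4,4,5,5-tetramethyl-1,3,2-dioxaborolane | CC1(C)OB(OC1(C)C)c1ccc(OC)c2c(OCOC)cc(C)cc12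
F7 | step 6 | 8-bromo-5-methoxy-4-(methoxymethoxy)naphthalene-2-carbaldehyde | O=Cc1cc(OCOC)c2c(OC)ccc(Br)c2c1
F8 | step 6 | N'-[(E)-[8-bromo-5-methoxy-4-(methoxymethoxy)naphthalen-2-yl]methylidene]-4-methylbenzenesulfonohydrazide | Cc1ccc(cc1)S(=O)(=O)N/N=C/c1cc(OCOC)c2c(OC)ccc(Br)c2c1
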